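**Assumption:** The target SMILES corresponds to the (R)-configured α-hydroxy ketone. The enantiomer of the NHC catalyst in Step 6 is chosen to deliver (R), and the sense of induction would be confirmed experimentally.

## Retrosynthetic overview
1. Glycybridin C is the α-hydroxy dihydrochalcone ArC(=O)–CH(OH)–CH2Ar′. It comes from one radical three-component coupling: an aryl radical (ring B) adds to the CH2 terminus of vinyl acetate, and the resulting α-acetoxyalkyl radical couples enantioselectively with the chiral NHC-bound ketyl (Breslow) radical of the ring-A aldehyde.
2. The Ar′–CH2 bond and the C(=O)–CH(O) bond form in this one operation, and the carbinol stereocenter is set in the radical–radical coupling.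
3. No rings are constructed, since both arenes are pre-formed. The ring-A aldehyde is built from resorcinol by double directed ortho-metalation. The ring-B iodide is built from 4-iodophenol by ortho-prenylation.
4. A final acid step removes all MOM groups and the acetate.

## Route

**Step 1**
Reactants: **1** resorcinol
Product: **2** 1,3-bis(methoxymethoxy)benzene
Conditions: NaH, THF/DMF, 0 °C; then MOMCl, 0 °C → 25 °C
Reagents that add atoms: chloromethyl methyl ether (MOMCl), ClCOC
Why: Double O-alkylation of the phenoxides gives robust acetals that later direct lithiation.

**Step 2**
Reactants: **2**; **3** prenyl bromide (1-bromo-3-methylbut-2-ene)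
Product: **4** 2-prenyl-1,3-bis(methoxymethoxy)benzene
Conditions: n-BuLi, Et2O, 0 °C; then CuI (10 mol %), **3**, −20 → 25 °C
Reagents that add atoms: prenyl bromide (**3**), CC(C)=CCBr
Why: Directed ortho-metalation occurs at C2, between the two OMOM groups, and Cu-catalysed SN2 allylation installs the prenyl group at the ring-A position flanked by both oxygens.

**Step 3**
Reactants: **4**
Product: **5** 2,4-bis(methoxymethoxy)-3-prenylbenzaldehyde
Conditions: s-BuLi, TMEDA, THF, −78 °C; then DMF, −78 → 0 °C; aq. NH4Cl
Reagents that add atoms: N,N-dimethylformamide, CN(C)C=O (supplies the CHO group)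
Why: C2 is blocked, so OMOM-directed lithiation goes to C4 (the two open positions are equivalent by symmetry), and DMF gives the aldehyde (directed ortho-metalation/formylation).

**Step 4**
Reactants: **6** 4-iodophenol; **3** prenyl bromide
Product: **7** 4-iodo-2-(3-methylbut-2-en-1-yl)phenol
Conditions: NaOH (1.0 equiv), H2O, 0 → 25 °C, 12 h, prenyl bromide (0.9 equiv)
Reagents that add atoms: prenyl bromide (**3**), CC(C)=CCBr
Why: The hydrogen-bonded phenoxide in water is C-alkylated at the open ortho position, because the para position is blocked (Kornblum-type C-alkylation).

**Step 5**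
Reactants: **7**
Product: **8** 4-iodo-1-(methoxymethoxy)-2-prenylbenzene
Conditions: MOMCl, i-Pr2NEt, CH2Cl2, 0 → 25 °C
Reagents that add atoms: MOMCl, ClCOC
Why: The free phenol would interfere with the photoredox/NHC step, so it is masked as an acetal.

**Step 6 (key radical step)**
Reactants: **5** aldehyde; **8** aryl iodide; **9** vinyl acetate
Product: **10** (R)-1-[2,4-bis(MOM-oxy)-3-prenylphenyl]-3-[4-(MOM-oxy)-3-prenylphenyl]-1-oxopropan-2-yl acetate
Conditions: chiral aminoindanol-derived N-mesityl triazolium salt (20 mol %), Ir(ppy)3 (1 mol %), Cs2CO3 (1.5 equiv), **8** (1.5 equiv), **9** (10 equiv), PhCF3, blue LEDs, 25 °C, 24 h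
Reagents that add atoms: vinyl acetate (**9**), C=COC(C)=O; the aryl iodide **8** is the other incorporated partner
Why: Proposed new method: excited Ir(ppy)3 reduces ArI to the aryl radical, which adds to the CH2 terminus of vinyl acetate to form the α-acetoxyalkyl radical (a Meerwein-type arylation). Ir(IV) oxidises the NHC–aldehyde Breslow intermediate to its persistent radical, and this radical couples with the α-acetoxyalkyl radical. The chiral NHC scaffold selects one face of the planar radical, setting the (R) carbinol carbon, and NHC elimination releases the ketone (the net process is redox-neutral). The closest known reaction types are NHC/photoredox radical acylation, in which Breslow-derived radicals couple with alkyl radicals, and aryl-radical addition to vinyl acetate.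

**Step 7**
Reactants: **10**
Product: **11** glycybridin C, (R)-2-hydroxy-1-(2,4-dihydroxy-3-prenylphenyl)-3-(4-hydroxy-3-prenylphenyl)propan-1-one
Conditions: conc. HCl (10 equiv), MeOH, 45 °C, 6 h
Reagents that add atoms: none
Why: Acid-catalysed acetal exchange removes the three MOM groups and acid methanolysis removes the acetate. Base is avoided so the α-stereocenter, which is not touched in this step, cannot epimerise through an enediol (global deprotection).

## Compound list
1 | resorcinol | Oc1cccc(O)c1 | starting material
2 | 1,3-bis(methoxymethoxy)benzene | COCOc1cccc(OCOC)c1 | intermediate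
3 | prenyl bromide | CC(C)=CCBr | starting material
4 | 2-prenyl-1,3-bis(methoxymethoxy)benzene | CC(C)=CCc1c(OCOC)cccc1OCOC | intermediate
5 | 2,4-bis(methoxymethoxy)-3-prenylbenzaldehyde | O=Cc1ccc(OCOC)c(CC=C(C)C)c1OCOC | intermediate
6 | 4-iodophenol | Oc1ccc(I)cc1 | starting material
7 | 4-iodo-2-prenylphenol | CC(C)=CCc1cc(I)ccc1O | intermediate
8 | 4-iodo-1-(methoxymethoxy)-2-prenylbenzene | CC(C)=CCc1cc(I)ccc1OCOC | intermediate
9 | vinyl acetate | CC(=O)OC=C | starting material
10 | (R)-α-acetoxy ketone, tris-MOM ether | CC(C)=CCc1cc(C[C@@H](OC(C)=O)C(=O)c2ccc(OCOC)c(CC=C(C)C)c2OCOC)ccc1OCOC | intermediate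
11 | glycybridin C | CC(C)=CCc1cc(C[C@@H](O)C(=O)c2ccc(O)c(CC=C(C)C)c2O)ccc1O | target

## Totals
Total steps: 7. Longest linear sequence: 5 steps (1 → 2 → 3 → 6 → 7, from resorcinol).

## Three steps most likely to fail
1. **Step 6 (radical three-component coupling).** Aryl radicals may abstract H from the doubly activated prenyl CH2 (causing hydrodeiodination), the NHC may be acylated by vinyl acetate, and the enantioselectivity for an α-acetoxyalkyl radical is unproven.
   Fallback: run the coupling with an achiral NHC to give racemic **10**, then resolve by lipase-catalysed enantioselective deacetylation of the acetate (with whichever lipase from a commercial panel proves (R)-selective) and carry the (R)-alcohol forward.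
2. **Step 7 (global acidic deprotection).** Prenyl cyclisation to a chroman, or erosion of the α-stereocenter, could occur under the acidic conditions.
   Fallback: re-plan the protecting groups as phenol acetates (prenylate 2,4-dihydroxybenzaldehyde at C3 and Ac2O-protect it; prepare 4-iodo-2-prenylphenyl acetate), so that one mild NH3/MeOH step at 0 °C releases every oxygen with no acid.
3. **Step 4 (ortho-C-prenylation of 4-iodophenol).** O-Alkylation and di-prenylation compete, so the yield may be low.
   Fallback: phenol → MOM ether → directed ortho-lithiation/CuI-prenylation → para-iodination with NIS, which takes three steps but is regiospecific.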